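**Plan**

1. Retrosynthetic cuts, in order: the C4 ester C–O; the formyl carbon together with C7=C6 (back to a C7 ketone); the cyclopentane bond C2–C3; then C8–C8a and C4–C3a in one (5+2) oxidopyrylium–alkene cycloaddition, with C8 re-tied to the C4 oxygen as a bridge.
2. Enabling feature: in the seven-membered ring the run C8–C7–C6–C5–C4 carries oxygen on C4 and an sp2 carbon at C7, the pattern of a 3-oxidopyrylium (ring oxygen becomes C4–O, oxido carbon becomes C7); C8a–C3a is its two-carbon partner.
3. The ring fusion is trans (8a-methyl anti to H-3a), so the partner must be an acyclic (E)-trisubstituted alkene, not a cyclopentene; the five-membered ring is closed only after the oxygen bridge is opened.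
4. Helpers: an ester tether from the ylide carbon (future C8) to the C2 oxygen, later lost as CO2 and exchanged for iodide; a resolved C3 carbinol that steers the alkene face and is then oxidised; the oxygen bridge, opened by SmI2.
5. Forward order: alkenyl diol → furylglycolate ester → pyranone → (5+2) (seven-membered ring, bridge and lactone at once) → iodide and ketone → SmI2 bridge opening with Barbier closure of the cyclopentanol → C6 formylation with carbonyl transposition → esterification.
6. Stereochemistry: the alkene geometry gives the trans fusion; the exo tether puts the C4 oxygen syn to H-3a; the (R)-carbinol from a Sharpless kinetic resolution fixes the absolute sense; C3 is set in the chelation-controlled Barbier step.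

Key step: step 7

Remark: atom locants C1 to C8a are those of the azulene core of the target and are used for all intermediates; "exo" means on the side of the bridging oxygen.

**Step 1**
Reactants: 1 but-3-yn-1-ol; 2 2-methylpropanal
Product: 4 rac-(E)-3,6-dimethylhept-3-ene-1,5-diol, via alkenylalane 3 (not isolated)
Conditions: Me3Al (3 equiv), Cp2ZrCl2 (0.25 equiv), CH2Cl2, 0 °C to rt; then 2, −30 to 0 °C; aq. potassium sodium tartrate
Reagents that add atoms: trimethylaluminium, C[Al](C)C
Why: Negishi zirconium-catalysed carboalumination adds methyl and aluminium syn with aluminium at the terminus, and the alkenylalane adds to the aldehyde with retention, so the (E)-trisubstituted alkene (methyl cis to the carbinol carbon) is fixed while the carbinol centre forms racemic.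

**Step 2**
Reactants: 4 rac-(E)-3,6-dimethylhept-3-ene-1,5-diol
Product: 5 (3E,5R)-3,6-dimethylhept-3-ene-1,5-diol
Conditions: Ti(OiPr)4 (0.2 equiv), L-(+)-diisopropyl tartrate (0.3 equiv), t-BuOOH (0.6 equiv), 4 Å MS, CH2Cl2, −20 °C, stopped near 60% conversion
Reagents that add atoms: none
Why: Sharpless kinetic resolution, in which the L-(+)-tartrate catalyst should epoxidise the (5S)-allylic alcohol faster and leave the (5R)-diol; the cis methyl slows the reaction but should not change its sense.

**Step 3**
Reactants: 5 (3E,5R)-3,6-dimethylhept-3-ene-1,5-diol; 6 2-(furan-2-yl)-2-oxoacetic acid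
Product: 7 (3E,5R)-5-hydroxy-3,6-dimethylhept-3-en-1-yl 2-(furan-2-yl)-2-oxoacetate
Conditions: EDC·HCl (1.05 equiv), DMAP (0.1 equiv), CH2Cl2, −20 to 0 °C
Reagents that add atoms: none
Why: Steglich-type carbodiimide esterification should take the primary hydroxyl in preference to the hindered secondary allylic one, and no stereocentre is touched.

**Step 4**
Reactants: 7 (3E,5R)-5-hydroxy-3,6-dimethylhept-3-en-1-yl 2-(furan-2-yl)-2-oxoacetate
Product: 8 (3E,5R)-5-hydroxy-3,6-dimethylhept-3-en-1-yl 2-(furan-2-yl)-2-hydroxyacetate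
Conditions: NaBH4 (0.5 equiv), MeOH–THF, −40 °C
Reagents that add atoms: none
Why: Borohydride reduction of the α-keto ester ketone, which is far more electrophilic than the ester, gives the furfuryl alcohol needed next; the new carbinol centre is uncontrolled and is erased in step 7.

**Step 5**
Reactants: 8 (3E,5R)-5-hydroxy-3,6-dimethylhept-3-en-1-yl 2-(furan-2-yl)-2-hydroxyacetate
Product: 11 (3E,5R)-5-hydroxy-3,6-dimethylhept-3-en-1-yl 6-hydroxy-3-oxo-3,6-dihydro-2H-pyran-2-carboxylate, via endoperoxide 9 (not isolated), via enedione 10 (not isolated)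
Conditions: O2, visible light, tetraphenylporphyrin (cat.), CH2Cl2, −78 °C; then Me2S, −78 °C to rt
Reagents that add atoms: oxygen, O=O
Why: Photooxygenative Achmatowicz rearrangement, in which singlet oxygen adds (4+2) to the furan much faster than it attacks the trisubstituted alkene, Me2S reduces the endoperoxide to the cis-enedione and the carbinol closes onto the aldehyde; the two pyranone sp3 centres form as mixtures and become sp2 in step 7.

**Step 6**
Reactants: 11 (3E,5R)-5-hydroxy-3,6-dimethylhept-3-en-1-yl 6-hydroxy-3-oxo-3,6-dihydro-2H-pyran-2-carboxylate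
Product: 12 (3E,5R)-5-hydroxy-3,6-dimethylhept-3-en-1-yl 6-acetoxy-3-oxo-3,6-dihydro-2H-pyran-2-carboxylate
Conditions: Ac2O (1.05 equiv), pyridine, CH2Cl2, −20 °C
Reagents that add atoms: acetic anhydride, CC(=O)OC(C)=O
Why: Acetylation should take the hemiacetal hydroxyl, which is more acidic and less hindered than the carbinol flanked by isopropyl, and installs the leaving group for ylide formation.

**Step 7**
Reactants: 12 (3E,5R)-5-hydroxy-3,6-dimethylhept-3-en-1-yl 6-acetoxy-3-oxo-3,6-dihydro-2H-pyran-2-carboxylate
Product: 14 lactone-bridged cycloadduct (8-oxabicyclo[3.2.1]oct-3-en-2-one fused to a δ-lactone), via oxidopyrylium ylide 13 (not isolated)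
Conditions: i-Pr2NEt (2 equiv), MeCN (0.005 M), 70 °C
Reagents that add atoms: none
Why: Proposed new method: i-Pr2NEt removes acetic acid from 12 (the pyranone C2–H lies between ketone and ester) to give the 2-alkoxycarbonyl-3-oxidopyrylium 13, whose two oxygen-flanked termini add suprafacially to the tethered alkene in a concerted thermal (5+2) dipolar cycloaddition that forms C8–C8a and C4–C3a; the closest known reaction type is the intramolecular oxidopyrylium–alkene (5+2) cycloaddition of 6-acetoxypyranones that carry the alkene on a carbon or ether tether at C2, and the new element is an ester tether whose acyl carbon sits on the ylide, which makes the dipole electron-poor and matches it to the electron-rich alkene. Rings: the cycloheptenone is closed by the cycloaddition across the pyrylium (its ring oxygen becomes the C8–O–C4 bridge), and the δ-lactone closes as a fused six-membered tether ring in which the planar s-cis ester can span only the small bridgehead-to-exo torsion, which fixes the regiochemistry and the exo position of C1. Stereocentres C8a and C3a follow from suprafacial addition to the (E)-alkene, so methyl and the carbinol side chain (cis on the alkene) end endo while C1 and H-3a end exo, which is the trans ring-fusion pattern of the target; C4 and the temporary centre C8 are fixed by the one-atom bridge, whose oxygen is therefore syn to the exo H-3a. The absolute sense comes from the (R)-carbinol, which should sit in the A(1,3)-minimised rotamer (C–H eclipsing the alkene toward the cis methyl) so that the ylide adds anti to isopropyl, past the small hydroxyl. The step needs the intramolecular addition to beat ylide dimerisation and the ester s-trans preference, which high dilution, a polar solvent and heat should secure, and any minor facial isomer is a diastereomer that is removed before the carbinol is oxidised.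

**Step 8**
Reactants: 14 lactone-bridged cycloadduct
Product: 15 dihydro cycloadduct (C5–C6 saturated)
Conditions: H2 (1 atm), 10% Pd/C, EtOAc, rt
Reagents that add atoms: none
Why: Heterogeneous hydrogenation of the only C=C bond (the enone) removes a competing reducible group before the samarium step and creates no stereocentre.

**Step 9**
Reactants: 15 dihydro cycloadduct
Product: 17 bridged iodo acid (2-oxo-8-oxabicyclo[3.2.1]octane-1-carboxylic acid with 2-iodoethyl arm), via silyl ester 16 (not isolated)
Conditions: Me3SiCl, NaI, MeCN, 50 °C; then aq. Na2S2O3, pH 3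
Reagents that add atoms: sodium iodide, [Na+].[I-]
Why: Ester dealkylation by iodotrimethylsilane made in situ, with SN2 attack of iodide at the primary O–CH2 carbon of the activated lactone; the carboxylate is held as its silyl ester so it cannot re-close, and the bridgehead β-keto acid cannot decarboxylate because no planar enol is possible.

**Step 10**
Reactants: 17 bridged iodo acid
Product: 18 bridged keto iodo acid (side-chain carbinol oxidised to the 2-methylpropanoyl ketone)
Conditions: Dess–Martin periodinane, CH2Cl2, 0 °C to rt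
Reagents that add atoms: none
Why: Dess–Martin oxidation under neutral conditions turns the C3 carbinol, whose steering role is finished, into the isopropyl ketone without epimerising C3a or eliminating the β-oxygen.

**Step 11**
Reactants: 18 bridged keto iodo acid
Product: 21 (3R,3aS,4S,8aR)-3,4-dihydroxy-8a-methyl-3-(propan-2-yl)octahydroazulen-7(1H)-one, via ring-opened iodo ketone 19 (not isolated), via β-keto acid 20 (not isolated)
Conditions: KN(SiMe3)2 (1.0 equiv), THF, −78 °C; SmI2 (5 equiv), HMPA, −78 to 0 °C; then 1 M HCl, 45 °C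
Reagents that add atoms: none
Why: SmI2 should first cleave the C8–O bond α to the C7 ketone (α-alkoxy ketone reduction), which releases the trans ring fusion and stores C7 as its samarium enolate, and then reduce the primary iodide for an intramolecular samarium Barbier addition to the C3 ketone; chelation of that ketone by the new C4 samarium alkoxide and the preference of isopropyl to lie anti to C4 and the angular methyl should set C3 with its hydroxyl cis to the C3a–C4 bond, and the acidic work-up decarboxylates the β-keto acid.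

**Step 12**
Reactants: 21 (3R,3aS,4S,8aR)-3,4-dihydroxy-8a-methyl-3-(propan-2-yl)octahydroazulen-7(1H)-one
Product: 22 (3R,3aS,4S,6E,8aR)-6-[(dimethylamino)methylidene]-3,4-dihydroxy-8a-methyl-3-(propan-2-yl)octahydroazulen-7(1H)-one
Conditions: t-BuOCH(NMe2)2 (3 equiv), toluene, 90 °C
Reagents that add atoms: tert-butoxybis(dimethylamino)methane, CN(C)C(OC(C)(C)C)N(C)C
Why: Aminomethylenation with Bredereck's reagent should occur at C6 because C8 is neopentyl-like next to the quaternary C8a, and it brings in the future formyl carbon.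

**Step 13**
Reactants: 22 (3R,3aS,4S,6E,8aR)-6-[(dimethylamino)methylidene]-3,4-dihydroxy-8a-methyl-3-(propan-2-yl)octahydroazulen-7(1H)-one
Product: 24 (3R,3aS,4S,8aR)-3,4-dihydroxy-8a-methyl-3-(propan-2-yl)-1,2,3,3a,4,5,8,8a-octahydroazulene-6-carbaldehyde, via amino allylic alcohol 23 (not isolated)
Conditions: LiAlH4, THF, −20 °C; then 1 M HCl, THF, rt
Reagents that add atoms: water, O
Why: Hydride 1,2-reduction of the vinylogous amide followed by acid-induced loss of water and hydrolysis of the iminium (enaminone-to-enal 1,3-carbonyl transposition) places the double bond at C7=C6 and the aldehyde on C6, and no stereocentre is involved.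

**Step 14**
Reactants: 24 (3R,3aS,4S,8aR)-3,4-dihydroxy-8a-methyl-3-(propan-2-yl)-1,2,3,3a,4,5,8,8a-octahydroazulene-6-carbaldehyde; 25 4-[(tert-butyldimethylsilyl)oxy]benzoic acid
Product: 26 (3R,3aS,4S,8aR)-6-formyl-3-hydroxy-8a-methyl-3-(propan-2-yl)-1,2,3,3a,4,5,8,8a-octahydroazulen-4-yl 4-[(tert-butyldimethylsilyl)oxy]benzoate
Conditions: EDC·HCl, DMAP (0.2 equiv), CH2Cl2, rt
Reagents that add atoms: none
Why: Steglich esterification acylates the secondary C4 hydroxyl with retention, the tertiary C3 hydroxyl being inert.

**Step 15**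
Reactants: 26 (3R,3aS,4S,8aR)-6-formyl-3-hydroxy-8a-methyl-3-(propan-2-yl)-1,2,3,3a,4,5,8,8a-octahydroazulen-4-yl 4-[(tert-butyldimethylsilyl)oxy]benzoate
Product: 27 (3R,3aS,4S,8aR)-6-formyl-3-hydroxy-8a-methyl-3-(propan-2-yl)-1,2,3,3a,4,5,8,8a-octahydroazulen-4-yl 4-hydroxybenzoate
Conditions: HF·pyridine, pyridine, THF, 0 °C
Reagents that add atoms: none
Why: Fluoride cleavage of the aryl silyl ether under buffered conditions should leave the ester, the enal and the tertiary alcohol untouched.

**Compound list**

1 | but-3-yn-1-ol | C#CCCO | starting material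
2 | 2-methylpropanal | CC(C)C=O | starting material
3 | (E)-alkenylalane: dimethyl[4-(dimethylalumanyloxy)-2-methylbut-1-en-1-yl]alumane | C[Al](C)/C=C(\C)CCO[Al](C)C | intermediate (not isolated)
4 | rac-(E)-3,6-dimethylhept-3-ene-1,5-diol | CC(C)C(O)/C=C(\C)CCO | intermediate
5 | (3E,5R)-3,6-dimethylhept-3-ene-1,5-diol | CC(C)[C@@H](O)/C=C(\C)CCO | intermediate
6 | 2-(furan-2-yl)-2-oxoacetic acid | O=C(O)C(=O)c1ccco1 | starting material
7 | (3E,5R)-5-hydroxy-3,6-dimethylhept-3-en-1-yl 2-(furan-2-yl)-2-oxoacetate | CC(C)[C@@H](O)/C=C(\C)CCOC(=O)C(=O)c1ccco1 | intermediate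
8 | (3E,5R)-5-hydroxy-3,6-dimethylhept-3-en-1-yl 2-(furan-2-yl)-2-hydroxyacetate (both epimers at the glycolate carbon) | CC(C)[C@@H](O)/C=C(\C)CCOC(=O)C(O)c1ccco1 | intermediate
9 | furan endoperoxide of 8 (2,3,7-trioxabicyclo[2.2.1]hept-5-ene) | CC(C)[C@@H](O)/C=C(\C)CCOC(=O)C(O)C12C=CC(OO1)O2 | intermediate (not isolated)
10 | (3E,5R)-5-hydroxy-3,6-dimethylhept-3-en-1-yl (Z)-2-hydroxy-3,6-dioxohex-4-enoate | CC(C)[C@@H](O)/C=C(\C)CCOC(=O)C(O)C(=O)/C=C\C=O | intermediate (not isolated)
11 | (3E,5R)-5-hydroxy-3,6-dimethylhept-3-en-1-yl 6-hydroxy-3-oxo-3,6-dihydro-2H-pyran-2-carboxylate (mixture at the two pyranone sp3 carbons) | CC(C)[C@@H](O)/C=C(\C)CCOC(=O)C1OC(O)C=CC1=O | intermediate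
12 | (3E,5R)-5-hydroxy-3,6-dimethylhept-3-en-1-yl 6-acetoxy-3-oxo-3,6-dihydro-2H-pyran-2-carboxylate | CC(C)[C@@H](O)/C=C(\C)CCOC(=O)C1OC(OC(C)=O)C=CC1=O | intermediate
13 | 2-{[(3E,5R)-5-hydroxy-3,6-dimethylhept-3-en-1-yl]oxycarbonyl}pyrylium-3-olate | CC(C)[C@@H](O)/C=C(\C)CCOC(=O)c1[o+]cccc1[O-] | intermediate (not isolated)
14 | cycloadduct: 8-oxabicyclo[3.2.1]oct-3-en-2-one (oxygen bridge C8–O–C4) whose C8 acyl group is closed as a δ-lactone onto the exo CH2CH2O arm of C8a; 8a-methyl endo; C3a bears exo H and the endo (1R)-1-hydroxy-2-methylpropyl group | CC(C)[C@@H](O)[C@@H]1[C@@H]2C=CC(=O)[C@]3(O2)C(=O)OCC[C@@]13C | intermediate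
15 | dihydro derivative of 14 (C5–C6 saturated) | CC(C)[C@@H](O)[C@@H]1[C@@H]2CCC(=O)[C@]3(O2)C(=O)OCC[C@@]13C | intermediate
16 | trimethylsilyl ester of 17 | CC(C)[C@@H](O)[C@@H]1[C@@H]2CCC(=O)[C@](O2)(C(=O)O[Si](C)(C)C)[C@@]1(C)CCI | intermediate (not isolated)
17 | bridged iodo acid: 2-oxo-8-oxabicyclo[3.2.1]octane-1-carboxylic acid with 7-exo-(2-iodoethyl), 7-endo-methyl and 6-endo-[(1R)-1-hydroxy-2-methylpropyl] groups (bicycle locants; its C1 is target C8) | CC(C)[C@@H](O)[C@@H]1[C@@H]2CCC(=O)[C@](O2)(C(=O)O)[C@@]1(C)CCI | intermediate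
18 | bridged keto iodo acid: as 17 with the side chain oxidised to 6-endo-(2-methylpropanoyl) | CC(C)C(=O)[C@@H]1[C@@H]2CCC(=O)[C@](O2)(C(=O)O)[C@@]1(C)CCI | intermediate
19 | ring-opened iodo ketone, drawn as the neutral keto acid (present in the flask as samarium enolate, alkoxide and carboxylate): cycloheptanone with C4–OH, C3a 2-methylpropanoyl, C8a methyl and 2-iodoethyl, C8 carboxyl | CC(C)C(=O)[C@@H]1[C@@H](O)CCC(=O)C(C(=O)O)[C@@]1(C)CCI | intermediate (not isolated)
20 | β-keto acid: 8-carboxy derivative of 21 (C8 epimers) | CC(C)[C@]1(O)CC[C@]2(C)C(C(=O)O)C(=O)CC[C@H](O)[C@H]21 | intermediate (not isolated)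
21 | (3R,3aS,4S,8aR)-3,4-dihydroxy-8a-methyl-3-(propan-2-yl)octahydroazulen-7(1H)-one (trans-fused) | CC(C)[C@]1(O)CC[C@]2(C)CC(=O)CC[C@H](O)[C@H]21 | intermediate
22 | (3R,3aS,4S,6E,8aR)-6-[(dimethylamino)methylidene]-3,4-dihydroxy-8a-methyl-3-(propan-2-yl)octahydroazulen-7(1H)-one | CC(C)[C@]1(O)CC[C@]2(C)CC(=O)/C(=C/N(C)C)C[C@H](O)[C@H]21 | intermediate
23 | amino allylic alcohol: 7-hydroxy analogue of 22 (C7 epimers) | CC(C)[C@]1(O)CC[C@]2(C)CC(O)/C(=C/N(C)C)C[C@H](O)[C@H]21 | intermediate (not isolated)
24 | (3R,3aS,4S,8aR)-3,4-dihydroxy-8a-methyl-3-(propan-2-yl)-1,2,3,3a,4,5,8,8a-octahydroazulene-6-carbaldehyde | CC(C)[C@]1(O)CC[C@]2(C)CC=C(C=O)C[C@H](O)[C@H]21 | intermediate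
25 | 4-[(tert-butyldimethylsilyl)oxy]benzoic acid | CC(C)(C)[Si](C)(C)Oc1ccc(cc1)C(=O)O | starting material
26 | (3R,3aS,4S,8aR)-6-formyl-3-hydroxy-8a-methyl-3-(propan-2-yl)-1,2,3,3a,4,5,8,8a-octahydroazulen-4-yl 4-[(tert-butyldimethylsilyl)oxy]benzoate | CC(C)[C@]1(O)CC[C@]2(C)CC=C(C=O)C[C@H](OC(=O)c3ccc(O[Si](C)(C)C(C)(C)C)cc3)[C@H]21 | intermediate
27 | (3R,3aS,4S,8aR)-6-formyl-3-hydroxy-8a-methyl-3-(propan-2-yl)-1,2,3,3a,4,5,8,8a-octahydroazulen-4-yl 4-hydroxybenzoate | CC(C)[C@]1(O)CC[C@]2(C)CC=C(C=O)C[C@H](OC(=O)c3ccc(O)cc3)[C@H]21 | target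

**Step count and risks**

Total steps: 15. Longest linear sequence: 15 (the route is fully linear; 2, 6 and 25 are used as bought).

The three steps most likely to fail:

**Step 7 (proposed new method).** The ylide may dimerise, or the cycloaddition may be too slow because the ester tether must reach its s-cis rotamer and the alkene is trisubstituted; the facial bias of the carbinol may also be weak. The fallback uses the known intermolecular oxidopyrylium–enone (5+2) cycloaddition. It sets out from 4: iodination of the primary alcohol (I2, PPh3, imidazole) should give racemic (E)-7-iodo-2,5-dimethylhept-4-en-3-ol F1, and MnO2 the enone (E)-7-iodo-2,5-dimethylhept-4-en-3-one F2. 6-Acetoxy-2H-pyran-3(6H)-one F3 (from furfuryl alcohol by N-bromosuccinimide in aqueous THF, then Ac2O) with Et3N and excess F2 should give the racemic endo-acyl cycloadduct F4, since the enone carbonyl directs the methyl-bearing carbon to the nucleophilic ylide terminus; the exo isomer is removed. SmI2–HMPA then opens the bridge and closes the cyclopentanol in one pot to the racemic diol enone F5, and hydrogenation (H2, Pd/C) gives the racemic diol ketone F6. Lipase-mediated acetylation (Amano lipase PS, vinyl acetate) should acetylate the (4R) antipode, in line with the usual large/medium rule for secondary alcohols, and leave 21, where the route is rejoined.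

**Step 11.** The alkylsamarium may be protonated, the carboxylate may re-close onto the iodide before the Barbier addition, the C4 alkoxide and C3 ketone may undergo retro-aldol cleavage, or the facial selectivity at C3 may be poor. The fallback separates the two reductions and masks C7. It sets out from 17: SmI2 (2.2 equiv) in THF–MeOH at −78 °C only opens the bridge, and warm acidic work-up decarboxylates to the iodo diol ketone F11. PPTS, MeOH and HC(OMe)3 should lock the C4 hydroxyl and the C7 ketone as the bicyclic methyl ketal F12, so that Dess–Martin oxidation touches only the C3 carbinol and gives the keto ketal F13, now the only carbonyl in the molecule. SmI2–HMPA (or iodine–lithium exchange with t-BuLi at −100 °C) closes the cyclopentanol ketal F14, and aqueous HCl returns 21.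

**Step 9.** Lactone opening by iodide may be reversible (re-lactonisation of the carboxylate), or the silyl iodide may attack the ether bridge or the carbinol. The fallback sets out from 15: HCl in MeOH should open the lactone to the hydroxy methyl ester F7, and I2, PPh3 and imidazole convert the primary alcohol to the iodo methyl ester F8. Dess–Martin oxidation gives the keto iodo methyl ester F9, and SmI2–HMPA under the step 11 conditions (no base needed) gives the β-keto methyl ester F10. LiOH followed by warm dilute HCl hydrolyses and decarboxylates it to 21.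

**Further compounds**

F1 | step 7 | rac-(E)-7-iodo-2,5-dimethylhept-4-en-3-ol | CC(C)C(O)/C=C(\C)CCI
F2 | step 7 | (E)-7-iodo-2,5-dimethylhept-4-en-3-one | CC(C)C(=O)/C=C(\C)CCI
F3 | step 7 | 6-acetoxy-2H-pyran-3(6H)-one | CC(=O)OC1OCC(=O)C=C1
F4 | step 7 | racemic cycloadduct: 7-exo-(2-iodoethyl)-7-endo-methyl-6-endo-(2-methylpropanoyl)-8-oxabicyclo[3.2.1]oct-3-en-2-one (one enantiomer drawn) | CC(C)C(=O)[C@@H]1[C@@H]2C=CC(=O)[C@@H](O2)[C@@]1(C)CCI
F5 | step 7 | racemic 3,4-dihydroxy-8a-methyl-3-(propan-2-yl)-2,3,3a,4,8,8a-hexahydroazulen-7(1H)-one, relative configuration as in 21 (one enantiomer drawn) | CC(C)[C@]1(O)CC[C@]2(C)CC(=O)C=C[C@H](O)[C@H]21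
F6 | step 7 | racemic form of 21 (one enantiomer drawn) | CC(C)[C@]1(O)CC[C@]2(C)CC(=O)CC[C@H](O)[C@H]21
F7 | step 9 | bridged hydroxy methyl ester: methyl ester of the acid of 17 with a 2-hydroxyethyl arm in place of 2-iodoethyl | CC(C)[C@@H](O)[C@@H]1[C@@H]2CCC(=O)[C@](O2)(C(=O)OC)[C@@]1(C)CCO
F8 | step 9 | methyl ester of 17 | CC(C)[C@@H](O)[C@@H]1[C@@H]2CCC(=O)[C@](O2)(C(=O)OC)[C@@]1(C)CCI
F9 | step 9 | methyl ester of 18 | CC(C)C(=O)[C@@H]1[C@@H]2CCC(=O)[C@](O2)(C(=O)OC)[C@@]1(C)CCI
F10 | step 9 | methyl ester of 20 | CC(C)[C@]1(O)CC[C@]2(C)C(C(=O)OC)C(=O)CC[C@H](O)[C@H]21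
F11 | step 11 | iodo diol ketone: cycloheptanone with C4–OH, C3a (1R)-1-hydroxy-2-methylpropyl, C8a methyl and 2-iodoethyl | CC(C)[C@@H](O)[C@@H]1[C@@H](O)CCC(=O)C[C@@]1(C)CCI
F12 | step 11 | bicyclic methyl ketal of F11 (C4–O–C7 bridge, methoxy on C7) | CC(C)[C@@H](O)[C@@H]1[C@@H]2CC[C@@](OC)(O2)C[C@@]1(C)CCI
F13 | step 11 | keto ketal: F12 with the side-chain carbinol oxidised to the ketone | CC(C)C(=O)[C@@H]1[C@@H]2CC[C@@](OC)(O2)C[C@@]1(C)CCI
F14 | step 11 | cyclopentanol ketal: bicyclic C7 methyl ketal of 21 | CC(C)[C@]1(O)CC[C@]2(C)C[C@@]3(OC)CC[C@H](O3)[C@H]21
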